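Atoms carry labdane numbers. The route rests on cutting ring B at C5–C6 and C7–C8. Its only unsubstituted ethano unit, C6–C7, lies between C5, which sits between the quaternary carbons C4 and C10 of ring A, and C8, the sp2 carbon of the exocyclic methylene. The key step supplies C6–C7 from vinyltriphenylphosphonium bromide: the C8 nitronate of a monocyclic precursor adds to it, and the resulting ylide closes onto the C5 carbonyl (Michael addition, then intramolecular Wittig reaction), building ring B in one operation. The precursor is a 6,6-disubstituted 3-ethoxy-2-methylcyclohex-2-enone (ring A) that already carries the C10 methyl, the complete side chain on C9 and a nitromethyl group as C8.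

Key step: step 8

Remark: C17 is the exocyclic methylene carbon, C18 the oxygenated methylene on C4 and C20 the methyl on C10. The sense of induction of the chiral ligand in step 7 cannot be predicted; the enantiomer that leads to the (6S)-adduct is to be used.

Step 1
Reactants: 1 geraniol
Product: 2 geranyl triisopropylsilyl ether
Conditions: i-Pr3SiCl, imidazole, DMF, 0 °C → rt
Reagents that add atoms: triisopropylsilyl chloride, CC(C)[Si](Cl)(C(C)C)C(C)C
Why: Silyl ether formation at the primary allylic alcohol gives a group that should survive base, mild acid and dissolving metal and is removed only in the last step.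

Step 2
Reactants: 2 geranyl triisopropylsilyl ether
Product: 3 (2E)-6,7-epoxy-3,7-dimethyloct-2-en-1-yl triisopropylsilyl ether (racemic)
Conditions: mCPBA (1.0 equiv), NaHCO3, CH2Cl2, −20 → 0 °C
Reagents that add atoms: 3-chloroperoxybenzoic acid, OOC(=O)c1cccc(Cl)c1
Why: Prilezhaev epoxidation should take the remote, more electron-rich trisubstituted alkene because the 2,3-alkene is deactivated by the allylic oxygen; the epoxide stereocentre disappears in step 3.

Step 3
Reactants: 3 (2E)-6,7-epoxy-3,7-dimethyloct-2-en-1-yl triisopropylsilyl ether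
Product: 4 (4E)-4-methyl-6-(triisopropylsilyloxy)hex-4-enal
Conditions: H5IO6, THF–H2O, 0 °C
Reagents that add atoms: none
Why: Periodic acid opens the epoxide to the diol and cleaves it (glycol cleavage) to the aldehyde and acetone without touching the remaining alkene or the silyl ether.

Step 4
Reactants: 4 (4E)-4-methyl-6-(triisopropylsilyloxy)hex-4-enal
Product: 6 (1E,5E)-5-methyl-1-nitro-7-(triisopropylsilyloxy)hepta-1,5-diene, via nitro alcohol 5 (not isolated)
Conditions: CH3NO2, KOt-Bu (cat.), THF–t-BuOH, 0 °C; then MeSO2Cl, Et3N, CH2Cl2, −20 → 0 °C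
Reagents that add atoms: nitromethane, C[N+](=O)[O-]
Why: Henry (nitroaldol) addition followed by mesylation and base-induced elimination should give the conjugated (E)-nitroalkene, which is used at once because it can drift to the allylic nitro isomer.

Step 5
Reactants: 7 2-methylcyclohexane-1,3-dione
Product: 8 3-ethoxy-2-methylcyclohex-2-en-1-one
Conditions: EtOH, TsOH (cat.), toluene, reflux, Dean–Stark
Reagents that add atoms: ethanol, CCO
Why: Acid-catalysed enol ether formation from the cyclic 1,3-dione gives the vinylogous ester, which holds C3 at the ketone oxidation level and leaves C10 as the only enolisable carbon next to the C5 carbonyl.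

Step 6
Reactants: 8 3-ethoxy-2-methylcyclohex-2-en-1-one
Product: 10 3-ethoxy-2,6-dimethylcyclohex-2-en-1-one (racemic), via lithium dienolate 9 (not isolated)
Conditions: LiN(i-Pr)2, THF, −78 °C; CH3I, −78 → 0 °C
Reagents that add atoms: iodomethane, CI
Why: Kinetic deprotonation of a 3-alkoxyenone occurs at the alpha-prime carbon (Stork–Danheiser alkylation), so methylation places C20 on C10; this stereocentre is erased again by enolisation in step 7.

Step 7
Reactants: 10 3-ethoxy-2,6-dimethylcyclohex-2-en-1-one; 6 (1E,5E)-5-methyl-1-nitro-7-(triisopropylsilyloxy)hepta-1,5-diene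
Product: 12 (6S)-3-ethoxy-2,6-dimethyl-6-[(2S,5E)-5-methyl-1-nitro-7-(triisopropylsilyloxy)hept-5-en-2-yl]cyclohex-2-en-1-one, via lithium dienolate 11 (not isolated)
Conditions: LiN(i-Pr)2, C2-symmetric 1,2-dimethoxy-1,2-diphenylethane (1.3 equiv, the enantiomer that delivers 12), toluene, −78 °C; then 6, −78 °C; AcOH
Reagents that add atoms: none
Why: Proposed new method: the tetrasubstituted lithium enolate should add to the (E)-nitroalkene through the closed, lithium-bridged synclinal transition state of enolate–nitroalkene Michael additions (enolate oxygen and nitro group on the same lithium), which sets C9 and C10 together in the (6S*,2S*) relative sense, and the C2-symmetric diether held on that lithium is expected to make the two enolate faces unequal so that one enantiomer predominates; the closest known reaction types are the diastereoselective Michael addition of ketone lithium enolates to nitroalkenes and the chiral-diether-controlled conjugate addition of lithium ester enolates and aryllithiums to enoates and nitroalkenes.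

Step 8
Reactants: 12 (6S)-3-ethoxy-2,6-dimethyl-6-[(2S,5E)-5-methyl-1-nitro-7-(triisopropylsilyloxy)hept-5-en-2-yl]cyclohex-2-en-1-one; 13 vinyltriphenylphosphonium bromide
Product: 17 (1S,8aS)-5,8a-dimethyl-1-[(3E)-3-methyl-5-(triisopropylsilyloxy)pent-3-en-1-yl]-3,4,8,8a-tetrahydronaphthalene-2,6(1H,7H)-dione, via phosphonium nitronate 14 (not isolated), via ylide nitronate 15 (not isolated), via bicyclic potassium nitronate 16 (not isolated)
Conditions: KOt-Bu (1.0 equiv), THF–DMSO, 0 °C, then 13, 0 °C → rt; KOt-Bu (1.1 equiv), THF, −78 → 60 °C; then aq. TiCl3 (HCl), THF, 0 °C → rt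
Reagents that add atoms: water, O
Why: The potassium nitronate of 12 adds through C8 to the vinylphosphonium salt (C7–C8 bond); the ylide first formed is protonated by the acidic C8–H to give zwitterion 14, and the second equivalent of base regenerates the ylide 15, whose carbon C6 attacks the C5 carbonyl and expels Ph3P=O through the oxaphosphetane to give the C5=C6 bond, which is kept as the C5–C6 single bond once the dienol ether is hydrolysed. This is a Schweizer-type annulation (Michael addition to vinyltriphenylphosphonium bromide followed by intramolecular Wittig reaction), run here on a nitronate donor and a vinylogous ester carbonyl. Ring B closes in the 6-exo-trig mode at the C5 carbonyl, and no other ring size is within reach of the ylide. No stereocentre is created, since C5, C6 and C8 are trigonal in 16 and 17, C9 and C10 are carried through untouched and C5 is set only in step 10. The step needs a single C-alkylation of the nitronate, ylide formation at C6 rather than deprotonation elsewhere, and intramolecular olefination; these are secured by the acidity order (nitro CH2 far above the phosphonium alpha-CH, which is far above the gamma-CH of the enol ether), by the single carbonyl group in the molecule and by the quaternary C10, which blocks enolisation next to C5. Aqueous TiCl3 then turns the nitronate into the C8 ketone (Nef reaction) while the acid hydrolyses the dienol ether to the 4-methyl enone.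

Step 9
Reactants: 17 (1S,8aS)-5,8a-dimethyl-1-[(3E)-3-methyl-5-(triisopropylsilyloxy)pent-3-en-1-yl]-3,4,8,8a-tetrahydronaphthalene-2,6(1H,7H)-dione
Product: 18 (4aS,5R)-1,4a-dimethyl-6-methylidene-5-[(3E)-3-methyl-5-(triisopropylsilyloxy)pent-3-en-1-yl]-4,4a,5,6,7,8-hexahydronaphthalen-2(3H)-one
Conditions: Ph3PCH3Br, KN(SiMe3)2, THF, 0 °C; then 17, −78 → 0 °C
Reagents that add atoms: methyltriphenylphosphonium bromide, C[P+](c1ccccc1)(c1ccccc1)c1ccccc1.[Br-]
Why: Wittig methylenation should take the saturated C8 ketone in preference to the less electrophilic conjugated C3 carbonyl of the tetrasubstituted enone, and at low temperature any enolisation goes to C7, so C9 should keep its configuration.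

Step 10
Reactants: 18 (4aS,5R)-1,4a-dimethyl-6-methylidene-5-[(3E)-3-methyl-5-(triisopropylsilyloxy)pent-3-en-1-yl]-4,4a,5,6,7,8-hexahydronaphthalen-2(3H)-one
Product: 20 (1S,4aS,5R,8aS)-1-(hydroxymethyl)-1,4a-dimethyl-6-methylidene-5-[(3E)-3-methyl-5-(triisopropylsilyloxy)pent-3-en-1-yl]octahydronaphthalen-2(1H)-one, via lithium enolate 19 (not isolated)
Conditions: Li, NH3(l), THF, t-BuOH (1 equiv), −78 °C; isoprene; NH3 removed; CH2O (g), THF, −78 → −20 °C; aq. NH4Cl
Reagents that add atoms: formaldehyde, C=O
Why: Dissolving-metal reduction of the enone protonates C5 axially to give the trans-decalin and the regiodefined C3–C4 lithium enolate, which should take formaldehyde (reductive alkylation, aldol reaction) on the face opposite the axial C10 methyl, so that C18 ends equatorial and the C4 methyl axial.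

Step 11
Reactants: 20 (1S,4aS,5R,8aS)-1-(hydroxymethyl)-1,4a-dimethyl-6-methylidene-5-[(3E)-3-methyl-5-(triisopropylsilyloxy)pent-3-en-1-yl]octahydronaphthalen-2(1H)-one
Product: 21 (1S,2R,4aS,5R,8aS)-1-(hydroxymethyl)-1,4a-dimethyl-6-methylidene-5-[(3E)-3-methyl-5-(triisopropylsilyloxy)pent-3-en-1-yl]decahydronaphthalen-2-ol
Conditions: NaBH4, MeOH, −20 → 0 °C
Reagents that add atoms: none
Why: Hydride reduction with NaBH4 should attack the C3 ketone axially, from the face away from the axial C4 methyl, to give the equatorial C3 alcohol.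

Step 12
Reactants: 21 (1S,2R,4aS,5R,8aS)-1-(hydroxymethyl)-1,4a-dimethyl-6-methylidene-5-[(3E)-3-methyl-5-(triisopropylsilyloxy)pent-3-en-1-yl]decahydronaphthalen-2-ol
Product: 22 [(1S,2R,4aS,5R,8aS)-2-hydroxy-1,4a-dimethyl-6-methylidene-5-[(3E)-3-methyl-5-(triisopropylsilyloxy)pent-3-en-1-yl]decahydronaphthalen-1-yl]methyl (2E)-2-methylbut-2-enoate
Conditions: (E)-2-methylbut-2-enoyl chloride (1.1 equiv), pyridine, CH2Cl2, −20 → 0 °C
Reagents that add atoms: (E)-2-methylbut-2-enoyl chloride (tigloyl chloride), C/C=C(\C)C(Cl)=O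
Why: Esterification with the acid chloride is expected to go to the primary C18 hydroxyl, because the secondary C3 hydroxyl is flanked by the quaternary C4.

Step 13
Reactants: 22 [(1S,2R,4aS,5R,8aS)-2-hydroxy-1,4a-dimethyl-6-methylidene-5-[(3E)-3-methyl-5-(triisopropylsilyloxy)pent-3-en-1-yl]decahydronaphthalen-1-yl]methyl (2E)-2-methylbut-2-enoate
Product: 23 [(1S,2R,4aS,5R,8aS)-2-acetoxy-1,4a-dimethyl-6-methylidene-5-[(3E)-3-methyl-5-(triisopropylsilyloxy)pent-3-en-1-yl]decahydronaphthalen-1-yl]methyl (2E)-2-methylbut-2-enoate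
Conditions: Ac2O, pyridine, DMAP (cat.), CH2Cl2, rt
Reagents that add atoms: acetic anhydride, CC(=O)OC(C)=O
Why: DMAP-catalysed acetylation esterifies the remaining hindered secondary alcohol with retention at C3.

Step 14
Reactants: 23 [(1S,2R,4aS,5R,8aS)-2-acetoxy-1,4a-dimethyl-6-methylidene-5-[(3E)-3-methyl-5-(triisopropylsilyloxy)pent-3-en-1-yl]decahydronaphthalen-1-yl]methyl (2E)-2-methylbut-2-enoate
Product: 24 [(1S,2R,4aS,5R,8aS)-2-acetoxy-5-[(3E)-5-hydroxy-3-methylpent-3-en-1-yl]-1,4a-dimethyl-6-methylidenedecahydronaphthalen-1-yl]methyl (2E)-2-methylbut-2-enoate (CNP0148037.1)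
Conditions: HF·pyridine, pyridine, THF, 0 °C → rt
Reagents that add atoms: none
Why: Fluoride-mediated desilylation under buffered conditions should free the C15 allylic alcohol without ester cleavage or acyl migration, both other hydroxyls being acylated.

Compound list

1 | geraniol, (2E)-3,7-dimethylocta-2,6-dien-1-ol | CC(C)=CCC/C(C)=C/CO | starting material
2 | geranyl triisopropylsilyl ether | CC(C)=CCC/C(C)=C/CO[Si](C(C)C)(C(C)C)C(C)C | intermediate
3 | (2E)-6,7-epoxy-3,7-dimethyloct-2-en-1-yl triisopropylsilyl ether (racemic) | CC1(C)OC1CC/C(C)=C/CO[Si](C(C)C)(C(C)C)C(C)C | intermediate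
4 | (4E)-4-methyl-6-(triisopropylsilyloxy)hex-4-enal | O=CCC/C(C)=C/CO[Si](C(C)C)(C(C)C)C(C)C | intermediate
5 | (5E)-5-methyl-1-nitro-7-(triisopropylsilyloxy)hept-5-en-2-ol (racemic, not isolated) | [O-][N+](=O)CC(O)CC/C(C)=C/CO[Si](C(C)C)(C(C)C)C(C)C | intermediate
6 | (1E,5E)-5-methyl-1-nitro-7-(triisopropylsilyloxy)hepta-1,5-diene | [O-][N+](=O)/C=C/CC/C(C)=C/CO[Si](C(C)C)(C(C)C)C(C)C | intermediate
7 | 2-methylcyclohexane-1,3-dione | CC1C(=O)CCCC1=O | starting material
8 | 3-ethoxy-2-methylcyclohex-2-en-1-one | CCOC1=C(C)C(=O)CCC1 | intermediate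
9 | lithium 5-ethoxy-6-methylcyclohexa-1,5-dien-1-olate (not isolated) | CCOC1=C(C)C(O[Li])=CCC1 | intermediate
10 | 3-ethoxy-2,6-dimethylcyclohex-2-en-1-one (racemic) | CCOC1=C(C)C(=O)C(C)CC1 | intermediate
11 | lithium 5-ethoxy-2,6-dimethylcyclohexa-1,5-dien-1-olate (not isolated) | CCOC1=C(C)C(O[Li])=C(C)CC1 | intermediate
12 | (6S)-3-ethoxy-2,6-dimethyl-6-[(2S,5E)-5-methyl-1-nitro-7-(triisopropylsilyloxy)hept-5-en-2-yl]cyclohex-2-en-1-one | CCOC1=C(C)C(=O)[C@@](C)(CC1)[C@@H](C[N+](=O)[O-])CC/C(C)=C/CO[Si](C(C)C)(C(C)C)C(C)C | intermediate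
13 | vinyltriphenylphosphonium bromide, ethenyl(triphenyl)phosphonium bromide | C=C[P+](c1ccccc1)(c1ccccc1)c1ccccc1.[Br-] | starting material
14 | zwitterion of 12 in which C8 is a nitronate carbon bearing a 2-(triphenylphosphonio)ethyl group (not isolated) | CCOC1=C(C)C(=O)[C@@](C)(CC1)[C@@H](C(CC[P+](c1ccccc1)(c1ccccc1)c1ccccc1)=[N+]([O-])[O-])CC/C(C)=C/CO[Si](C(C)C)(C(C)C)C(C)C | intermediate
15 | potassium salt of the ylide derived from 14, Ph3P=CH–CH2 on the nitronate carbon C8 (not isolated) | CCOC1=C(C)C(=O)[C@@](C)(CC1)[C@@H](C(CC=P(c1ccccc1)(c1ccccc1)c1ccccc1)=[N+]([O-])[O-])CC/C(C)=C/CO[Si](C(C)C)(C(C)C)C(C)C.[K+] | intermediate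
16 | potassium aci-nitronate of (1S,8aS)-6-ethoxy-5,8a-dimethyl-1-[(3E)-3-methyl-5-(triisopropylsilyloxy)pent-3-en-1-yl]-2-nitro-1,2,3,7,8,8a-hexahydronaphthalene, ring B closed, 3-ethoxy-3,5-diene in rings A and B (not isolated) | [O-][N+]([O-])=C1CC=C2C(C)=C(OCC)CC[C@@]2(C)[C@@H]1CC/C(C)=C/CO[Si](C(C)C)(C(C)C)C(C)C.[K+] | intermediate
17 | (1S,8aS)-5,8a-dimethyl-1-[(3E)-3-methyl-5-(triisopropylsilyloxy)pent-3-en-1-yl]-3,4,8,8a-tetrahydronaphthalene-2,6(1H,7H)-dione, the C8 ketone with the 4-methyl-4-en-3-one in ring A | O=C1CCC2=C(C)C(=O)CC[C@@]2(C)[C@@H]1CC/C(C)=C/CO[Si](C(C)C)(C(C)C)C(C)C | intermediate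
18 | (4aS,5R)-1,4a-dimethyl-6-methylidene-5-[(3E)-3-methyl-5-(triisopropylsilyloxy)pent-3-en-1-yl]-4,4a,5,6,7,8-hexahydronaphthalen-2(3H)-one | C=C1CCC2=C(C)C(=O)CC[C@@]2(C)[C@@H]1CC/C(C)=C/CO[Si](C(C)C)(C(C)C)C(C)C | intermediate
19 | lithium (4aS,5R,8aS)-1,4a-dimethyl-6-methylidene-5-[(3E)-3-methyl-5-(triisopropylsilyloxy)pent-3-en-1-yl]-3,4,4a,5,6,7,8,8a-octahydronaphthalen-2-olate, trans-fused (not isolated) | C=C1CC[C@H]2[C@@](C)(CCC(O[Li])=C2C)[C@@H]1CC/C(C)=C/CO[Si](C(C)C)(C(C)C)C(C)C | intermediate
20 | (1S,4aS,5R,8aS)-1-(hydroxymethyl)-1,4a-dimethyl-6-methylidene-5-[(3E)-3-methyl-5-(triisopropylsilyloxy)pent-3-en-1-yl]octahydronaphthalen-2(1H)-one | C=C1CC[C@H]2[C@@](C)(CCC(=O)[C@]2(C)CO)[C@@H]1CC/C(C)=C/CO[Si](C(C)C)(C(C)C)C(C)C | intermediate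
21 | (1S,2R,4aS,5R,8aS)-1-(hydroxymethyl)-1,4a-dimethyl-6-methylidene-5-[(3E)-3-methyl-5-(triisopropylsilyloxy)pent-3-en-1-yl]decahydronaphthalen-2-ol | C=C1CC[C@H]2[C@@](C)(CC[C@@H](O)[C@]2(C)CO)[C@@H]1CC/C(C)=C/CO[Si](C(C)C)(C(C)C)C(C)C | intermediate
22 | [(1S,2R,4aS,5R,8aS)-2-hydroxy-1,4a-dimethyl-6-methylidene-5-[(3E)-3-methyl-5-(triisopropylsilyloxy)pent-3-en-1-yl]decahydronaphthalen-1-yl]methyl (2E)-2-methylbut-2-enoate | C=C1CC[C@H]2[C@@](C)(CC[C@@H](O)[C@]2(C)COC(=O)/C(C)=C/C)[C@@H]1CC/C(C)=C/CO[Si](C(C)C)(C(C)C)C(C)C | intermediate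
23 | [(1S,2R,4aS,5R,8aS)-2-acetoxy-1,4a-dimethyl-6-methylidene-5-[(3E)-3-methyl-5-(triisopropylsilyloxy)pent-3-en-1-yl]decahydronaphthalen-1-yl]methyl (2E)-2-methylbut-2-enoate | C=C1CC[C@H]2[C@@](C)(CC[C@@H](OC(C)=O)[C@]2(C)COC(=O)/C(C)=C/C)[C@@H]1CC/C(C)=C/CO[Si](C(C)C)(C(C)C)C(C)C | intermediate
24 | [(1S,2R,4aS,5R,8aS)-2-acetoxy-5-[(3E)-5-hydroxy-3-methylpent-3-en-1-yl]-1,4a-dimethyl-6-methylidenedecahydronaphthalen-1-yl]methyl (2E)-2-methylbut-2-enoate (CNP0148037.1) | C=C1CC[C@H]2[C@@](C)(CC[C@@H](OC(C)=O)[C@]2(C)COC(=O)/C(C)=C/C)[C@@H]1CC/C(C)=C/CO | target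

Total step count: 14. Longest linear sequence: 12 steps (steps 1–4, then 7–14); the ring A branch (steps 5–6) joins at step 7.

Steps most likely to fail

1. Step 7 (the labelled step). The ligand-bound lithium enolate may discriminate poorly between its two faces, giving low enantiomeric purity, or the hindered enolate may remove a C11 proton of the nitroalkene instead of adding to C9. Fallback, resolution in place of asymmetric induction: starting again from 10, the Michael addition is run with LiN(i-Pr)2 in THF at −78 °C without the ligand. This is the known closed-transition-state addition of ketone lithium enolates to nitroalkenes and should give racemic 12 with the same relative configuration. The enantiomers are separated by preparative chromatography on a chiral stationary phase, the (6R,2R)-enantiomer of the Michael adduct F1 is set aside, and the route is rejoined at 12.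

2. Step 8 (key step). Closure of the ylide onto the hindered, weakly electrophilic C5 carbonyl may be slower than intermolecular reactions of the ylide, or the nitronate may be alkylated twice. Fallback, two known steps in place of the annulation: from 12, CH2=CHMgBr (3 equiv, the first of which stores the nitro group as its nitronate) and CeCl3 in THF add to the C5 carbonyl. An AcOH quench and brief 1 M HCl (Stork–Danheiser transposition) should then give the 3-vinyl dienone F2. DBU in MeCN closes ring B by intramolecular 1,6-conjugate addition of the nitronate carbon C8 to the vinyl terminus C7, giving the C8-nitro enone F3. NaOMe followed by aqueous TiCl3 (Nef reaction) converts this into 17, where the route is rejoined.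

3. Step 10. The hindered tetrasubstituted enolate may capture gaseous formaldehyde incompletely (proton return), the substrate may be over-reduced, or the allylic silyloxy group may be lost reductively. Fallback, silyl enol ether route: from 18, the same Li/NH3 reduction is quenched with Me3SiCl/Et3N to give the trimethylsilyl enol ether F4. This is hydroxymethylated with aqueous formaldehyde and Sc(OTf)3 in THF–H2O (Mukaiyama aldol reaction), again on the face opposite the C10 methyl, to give 20, where the route is rejoined.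

Further compounds

F1 | step 7 | (6R)-3-ethoxy-2,6-dimethyl-6-[(2R,5E)-5-methyl-1-nitro-7-(triisopropylsilyloxy)hept-5-en-2-yl]cyclohex-2-en-1-one | CCOC1=C(C)C(=O)[C@](C)(CC1)[C@H](C[N+](=O)[O-])CC/C(C)=C/CO[Si](C(C)C)(C(C)C)C(C)C
F2 | step 8 | (4S)-3-ethenyl-2,4-dimethyl-4-[(2S,5E)-5-methyl-1-nitro-7-(triisopropylsilyloxy)hept-5-en-2-yl]cyclohex-2-en-1-one | C=CC1=C(C)C(=O)CC[C@@]1(C)[C@@H](C[N+](=O)[O-])CC/C(C)=C/CO[Si](C(C)C)(C(C)C)C(C)C
F3 | step 8 | C8-nitro analogue of 17, (4aS,5S)-1,4a-dimethyl-5-[(3E)-3-methyl-5-(triisopropylsilyloxy)pent-3-en-1-yl]-6-nitro-4,4a,5,6,7,8-hexahydronaphthalen-2(3H)-one (both C8 epimers) | [O-][N+](=O)C1CCC2=C(C)C(=O)CC[C@@]2(C)[C@@H]1CC/C(C)=C/CO[Si](C(C)C)(C(C)C)C(C)C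
F4 | step 10 | trimethylsilyl enol ether of the trans-fused 3-ketone, (4aS,5R,8aS)-1,4a-dimethyl-6-methylidene-5-[(3E)-3-methyl-5-(triisopropylsilyloxy)pent-3-en-1-yl]-2-(trimethylsilyloxy)-3,4,4a,5,6,7,8,8a-octahydronaphthalene | C=C1CC[C@H]2[C@@](C)(CCC(O[Si](C)(C)C)=C2C)[C@@H]1CC/C(C)=C/CO[Si](C(C)C)(C(C)C)C(C)C
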